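**Retrosynthetic overview**
- The target comes from an all-trans 2-aryl-4-aroyl-oxolane-3-carbaldehyde by reduction of the formyl group and removal of the phenol silyl groups.
- That oxolane comes from an enantioselective seven-to-five ring contraction (stepwise [1,3] O-to-C shift) of a racemic 5-aroyl-2-aryl-1,3-dioxepine, used as its silyl dienol ether. This step makes the C2–C3 bond, the oxolane ring and the C2 stereocentre; C3 and C4 then settle thermodynamically.
- The dioxepine comes from acetalisation of O-silyl syringaldehyde with a 2-aroylbut-2-ene-1,4-diol bis-silyl ether, itself made by rhodium hydroacylation of but-2-yne-1,4-diol bis-silyl ether with the same aldehyde.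
- O-Silyl syringaldehyde (source of both aryl groups, the ketone carbon and C2) comes from p-cresol by bromination/side-chain oxidation and copper-catalysed methoxylation.
- Ring order: both arene rings arrive with p-cresol; the 1,3-dioxepine is built first and is then contracted to the oxolane, the only new ring of the target.

Assumption: oxolane atoms are numbered O1, C2 (aryl), C3, C4 (aroyl), C5 throughout, so the target is (2S,3R,4S), all-trans; Ar = 4-(tert-butyldimethylsilyloxy)-3,5-dimethoxyphenyl.

**Route**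

Step 1
Reactants: 1 p-cresol
Product: 4 3,5-dibromo-4-hydroxybenzaldehyde, via dibromocresol 2 (not isolated), via benzal bromide 3 (not isolated)
Conditions: Br2 (2 equiv), o-dichlorobenzene, 35 °C; Br2 (2 equiv), 150 °C; then H2O, 100 °C
Reagents that add atoms: bromine (BrBr); water (O)
Why: Electrophilic aromatic bromination fills both positions ortho to the phenol, then free-radical side-chain bromination at 150 °C gives the benzal bromide, which water hydrolyses to the aldehyde (the established p-cresol process); no stereocentre.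

Step 2
Reactants: 4 3,5-dibromo-4-hydroxybenzaldehyde
Product: 5 syringaldehyde (4-hydroxy-3,5-dimethoxybenzaldehyde)
Conditions: NaOMe (4 equiv), CuCl (5 mol %), MeOH/DMF, 110 °C; aq. HCl
Reagents that add atoms: sodium methoxide ([Na+].[O-]C)
Why: Copper-catalysed nucleophilic aromatic methoxylation (Ullmann-type ether synthesis) replaces both bromides, the standard preparation of syringaldehyde; no stereocentre.

Step 3
Reactants: 5 syringaldehyde
Product: 6 4-(tert-butyldimethylsilyloxy)-3,5-dimethoxybenzaldehyde (ArCHO)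
Conditions: TBSCl, imidazole, DMF, rt
Reagents that add atoms: tert-butyldimethylsilyl chloride (CC(C)(C)[Si](C)(C)Cl)
Why: Corey silylation masks the phenol as an aryl TBS ether that tolerates the rhodium and Lewis-acid steps and is removed by K2CO3/MeOH at the end; no stereocentre.

Step 4
Reactants: 7 but-2-yne-1,4-diol
Product: 8 1,4-bis(triethylsilyloxy)but-2-yne
Conditions: Et3SiCl (2.2 equiv), imidazole, CH2Cl2, 0 °C to rt
Reagents that add atoms: chlorotriethylsilane (CC[Si](CC)(CC)Cl)
Why: Silylation keeps the propargylic OH groups out of the rhodium chemistry and provides the bis-silyl ether that later serves as the acetalisation partner; no stereocentre.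

Step 5
Reactants: 6 ArCHO and 8 1,4-bis(triethylsilyloxy)but-2-yne
Product: 9 (E)-1-Ar-4-(triethylsilyloxy)-2-[(triethylsilyloxy)methyl]but-2-en-1-one
Conditions: 8 (1.5 equiv), RhCl(PPh3)3 (5 mol %), 2-amino-3-picoline (40 mol %), PhCO2H (20 mol %), toluene, 90 °C
Reagents that add atoms: none
Why: Chelation-assisted rhodium-catalysed alkyne hydroacylation adds the formyl C–H syn across the symmetrical alkyne (no regiochemical issue), giving the E-enone whose two silyloxymethyl arms are cis as the seven-membered acetal requires; no stereocentre.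

Step 6
Reactants: 9 E-enone bis-silyl ether and 6 ArCHO
Product: 10 Ar-(2-Ar-4,7-dihydro-1,3-dioxepin-5-yl)methanone (racemic at the acetal carbon)
Conditions: 6 (1.05 equiv), TMSOTf (10 mol %), CH2Cl2, −78 to −30 °C; pyridine quench
Reagents that add atoms: none
Why: Noyori acetalisation (aldehyde plus bis-silyl ether, driven by disiloxane formation) closes the 1,3-dioxepine under cold aprotic conditions that spare the enone and the aryl silyl ethers; the new acetal stereocentre is racemic and is erased in step 8.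

Step 7
Reactants: 10 dioxepinyl aryl ketone
Product: 11 2-Ar-5-[Ar(triethylsilyloxy)methylidene]-4,5-dihydro-1,3-dioxepine (racemic, E/Z mixture)
Conditions: Et3SiOTf (1.3 equiv), Et3N (2 equiv), CH2Cl2, −78 to 0 °C
Reagents that add atoms: triethylsilyl trifluoromethanesulfonate (CC[Si](CC)(CC)OS(=O)(=O)C(F)(F)F)
Why: Soft enolisation (silyl triflate/amine) silylates the enone oxygen and removes a proton from the only γ-CH2 (next to a ring oxygen), giving the silyl dienol ether and moving the ring alkene into the vinyl-acetal position needed for the ring contraction; no new stereocentre.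

Step 8
Reactants: 11 silyl dienol ether
Product: 14 (2S,3S,4S)-4-(Ar-carbonyl)-2-Ar-oxolane-3-carbaldehyde (all-trans), via silyl enol ether aldehyde 12 (not isolated), via epimeric keto aldehydes 13 (not isolated)
Conditions: chiral imidodiphosphorimidate (IDPi) Brønsted acid (2 mol %, the antipode that gives 2S, fixed by a screen), toluene, −78 °C; then 0.5 M aq. HCl, THF, 0 °C; then DBU (0.2 equiv), CH2Cl2, 0 °C to rt
Reagents that add atoms: none
Why: Proposed new method: the IDPi acid is silylated by 11 to an Et3Si+/IDPi− ion pair that ionises the acetal C–O bond to the vinyl-ether oxygen, so both enantiomers of 11 converge on one achiral aryl oxocarbenium/bis-silyloxydiene intermediate, and the vinyl-ether β-carbon then closes onto the oxocarbenium carbon inside the chiral anion pocket in a stepwise ionic [1,3] O-to-C shift (seven- to five-membered ring contraction, not pericyclic) that fixes C2 as S, after which C3 (α to CHO) and C4 (α to the ketone freed by HCl) are equilibrated by DBU to the all-trans isomer; the closest known reaction types are the Lewis-acid vinyl-acetal (Petasis–Ferrier-type) ring contraction of 4,5-dihydro-1,3-dioxepines and chiral-anion-directed Mukaiyama additions of silyl enol ethers to oxocarbenium ions.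

Step 9
Reactants: 14 all-trans keto aldehyde
Product: 16 (4-hydroxy-3,5-dimethoxyphenyl)[(3S,4R,5S)-5-(4-hydroxy-3,5-dimethoxyphenyl)-4-(hydroxymethyl)oxolan-3-yl]methanone (target), via bis-silyl keto alcohol 15 (not isolated)
Conditions: NaBH4 (1 equiv), EtOH/CH2Cl2, −78 °C; acetone; then K2CO3, MeOH, rt to 40 °C; aq. NH4Cl
Reagents that add atoms: none
Why: Chemoselective NaBH4 reduction of the aldehyde at −78 °C (far more electrophilic than the hindered, electron-rich aryl ketone), then carbonate methanolysis of both aryl silyl ethers; C2 and C3 are untouched and C4, still α to the ketone, stays in the thermodynamic trans arrangement.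

**Compound list**

1 | p-cresol (4-methylphenol) | Cc1ccc(O)cc1 | starting material
2 | 2,6-dibromo-4-methylphenol | Cc1cc(Br)c(O)c(Br)c1 | intermediate
3 | 2,6-dibromo-4-(dibromomethyl)phenol | BrC(Br)c1cc(Br)c(O)c(Br)c1 | intermediate
4 | 3,5-dibromo-4-hydroxybenzaldehyde | O=Cc1cc(Br)c(O)c(Br)c1 | intermediate
5 | syringaldehyde (4-hydroxy-3,5-dimethoxybenzaldehyde) | COc1cc(C=O)cc(OC)c1O | intermediate
6 | 4-(tert-butyldimethylsilyloxy)-3,5-dimethoxybenzaldehyde | COc1cc(C=O)cc(OC)c1O[Si](C)(C)C(C)(C)C | intermediate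
7 | but-2-yne-1,4-diol | OCC#CCO | starting material
8 | 1,4-bis(triethylsilyloxy)but-2-yne | CC[Si](CC)(CC)OCC#CCO[Si](CC)(CC)CC | intermediate
9 | (E)-1-[4-(tert-butyldimethylsilyloxy)-3,5-dimethoxyphenyl]-4-(triethylsilyloxy)-2-[(triethylsilyloxy)methyl]but-2-en-1-one | COc1cc(C(=O)/C(CO[Si](CC)(CC)CC)=C/CO[Si](CC)(CC)CC)cc(OC)c1O[Si](C)(C)C(C)(C)C | intermediate
10 | [4-(tert-butyldimethylsilyloxy)-3,5-dimethoxyphenyl]{2-[4-(tert-butyldimethylsilyloxy)-3,5-dimethoxyphenyl]-4,7-dihydro-1,3-dioxepin-5-yl}methanone, racemic | COc1cc(C(=O)C2=CCOC(c3cc(OC)c(O[Si](C)(C)C(C)(C)C)c(OC)c3)OC2)cc(OC)c1O[Si](C)(C)C(C)(C)C | intermediate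
11 | 2-[4-(tert-butyldimethylsilyloxy)-3,5-dimethoxyphenyl]-5-{[4-(tert-butyldimethylsilyloxy)-3,5-dimethoxyphenyl](triethylsilyloxy)methylidene}-4,5-dihydro-1,3-dioxepine, racemic, E/Z mixture | COc1cc(C(O[Si](CC)(CC)CC)=C2COC(c3cc(OC)c(O[Si](C)(C)C(C)(C)C)c(OC)c3)OC=C2)cc(OC)c1O[Si](C)(C)C(C)(C)C | intermediate
12 | (2S)-2-[4-(tert-butyldimethylsilyloxy)-3,5-dimethoxyphenyl]-4-{[4-(tert-butyldimethylsilyloxy)-3,5-dimethoxyphenyl](triethylsilyloxy)methylidene}oxolane-3-carbaldehyde, C3 epimers | COc1cc(C(O[Si](CC)(CC)CC)=C2CO[C@H](c3cc(OC)c(O[Si](C)(C)C(C)(C)C)c(OC)c3)C2C=O)cc(OC)c1O[Si](C)(C)C(C)(C)C | intermediate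
13 | (2S)-4-[4-(tert-butyldimethylsilyloxy)-3,5-dimethoxybenzoyl]-2-[4-(tert-butyldimethylsilyloxy)-3,5-dimethoxyphenyl]oxolane-3-carbaldehyde, kinetic mixture of C3/C4 epimers | COc1cc(C(=O)C2CO[C@H](c3cc(OC)c(O[Si](C)(C)C(C)(C)C)c(OC)c3)C2C=O)cc(OC)c1O[Si](C)(C)C(C)(C)C | intermediate
14 | (2S,3S,4S)-4-[4-(tert-butyldimethylsilyloxy)-3,5-dimethoxybenzoyl]-2-[4-(tert-butyldimethylsilyloxy)-3,5-dimethoxyphenyl]oxolane-3-carbaldehyde, all-trans | COc1cc(C(=O)[C@@H]2CO[C@H](c3cc(OC)c(O[Si](C)(C)C(C)(C)C)c(OC)c3)[C@H]2C=O)cc(OC)c1O[Si](C)(C)C(C)(C)C | intermediate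
15 | [4-(tert-butyldimethylsilyloxy)-3,5-dimethoxyphenyl]{(3S,4R,5S)-5-[4-(tert-butyldimethylsilyloxy)-3,5-dimethoxyphenyl]-4-(hydroxymethyl)oxolan-3-yl}methanone | COc1cc(C(=O)[C@@H]2CO[C@H](c3cc(OC)c(O[Si](C)(C)C(C)(C)C)c(OC)c3)[C@H]2CO)cc(OC)c1O[Si](C)(C)C(C)(C)C | intermediate
16 | (4-hydroxy-3,5-dimethoxyphenyl)[(3S,4R,5S)-5-(4-hydroxy-3,5-dimethoxyphenyl)-4-(hydroxymethyl)oxolan-3-yl]methanone (CID53356211) | COc1cc(C(=O)[C@@H]2CO[C@H](c3cc(OC)c(O)c(OC)c3)[C@H]2CO)cc(OC)c1O | target

**Step count and risks**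

Total steps: 9. Longest linear sequence: 8 (steps 1, 2, 3, 5, 6, 7, 8, 9; step 4 is a one-step side branch).

Three steps most likely to fail:

Step 8 (proposed new ring contraction). The reaction is untested: a racemic background pathway, poor facial control over the aryl oxocarbenium ion, or protodesilylation of 11 could erode yield or ee. Fallback with known chemistry, setting out from 11 and coming back at 14: the established achiral Lewis-acid vinyl-acetal ring contraction (TMSOTf 5 mol %, CH2Cl2, −78 °C) gives the racemic silyl enol ether aldehyde, that is 12 together with its mirror image, the (2R) silyl enol ether aldehyde F5. The HCl and DBU treatment of step 8 then gives 13 with its mirror-image epimer mixture F6, and finally racemic all-trans keto aldehyde, that is 14 with its (2R,3R,4R) enantiomer F7. Condensation with (1R,2R)-N,N'-dimethyl-1,2-diphenylethane-1,2-diamine (4 Å sieves, Et2O, rt) converts the racemate into two diastereomeric imidazolidines, the aminal of 14 F8 and the aminal of the enantiomer F9, which are separated by chromatography or crystallisation. Brief hydrolysis of F8 (5 % aq. HCl/Et2O, 0 °C) returns enantiopure 14, and the diamine is recovered.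

Step 5 (alkyne hydroacylation). The reaction class is known, but an internal alkyne with two propargylic silyl ethers may insert slowly, and the acidic co-catalyst may cleave some silyl ether. Fallback, setting out from 6 and 8 and coming back at 9: nickel-catalysed reductive coupling (Ni(cod)2 10 mol %, PBu3, Et3B, toluene, rt) adds the aldehyde and hydrogen syn across the alkyne to give the (E)-allylic O-diethylboryl ether F1. Aqueous work-up hydrolyses this to the (E)-allylic alcohol F2, and MnO2 (CH2Cl2, rt) oxidises the doubly activated alcohol F2 to 9.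

Step 6 (seven-membered acetal by the Noyori method). Closure of a 1,3-dioxepine from triethylsilyl (not trimethylsilyl) ethers on a hindered enone may be slow or incomplete. Fallback, setting out from 9 (with 6) and coming back at 10: PPTS in MeOH (0 °C to rt) removes both alkyl triethylsilyl groups, leaving the aryl TBS ether, to give the (E)-enone diol F3, whose E geometry keeps the 4-OH away from the carbonyl (no furan formation). Separately, 6 is converted with HC(OMe)3/PPTS in MeOH into the dimethyl acetal F4. Thermodynamic transacetalisation of F3 with F4 (PPTS cat., benzene, 50 °C, removal of MeOH over 5 Å sieves) then gives 10.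

Further compounds

F1 | step 5 | diethyl{(E)-1-[4-(tert-butyldimethylsilyloxy)-3,5-dimethoxyphenyl]-4-(triethylsilyloxy)-2-[(triethylsilyloxy)methyl]but-2-en-1-yloxy}borane, racemic, not isolated | COc1cc(C(OB(CC)CC)/C(CO[Si](CC)(CC)CC)=C/CO[Si](CC)(CC)CC)cc(OC)c1O[Si](C)(C)C(C)(C)C
F2 | step 5 | (E)-1-[4-(tert-butyldimethylsilyloxy)-3,5-dimethoxyphenyl]-4-(triethylsilyloxy)-2-[(triethylsilyloxy)methyl]but-2-en-1-ol, racemic | COc1cc(C(O)/C(CO[Si](CC)(CC)CC)=C/CO[Si](CC)(CC)CC)cc(OC)c1O[Si](C)(C)C(C)(C)C
F3 | step 6 | (E)-1-[4-(tert-butyldimethylsilyloxy)-3,5-dimethoxyphenyl]-4-hydroxy-2-(hydroxymethyl)but-2-en-1-one | COc1cc(C(=O)/C(CO)=C/CO)cc(OC)c1O[Si](C)(C)C(C)(C)C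
F4 | step 6 | tert-butyl[4-(dimethoxymethyl)-2,6-dimethoxyphenoxy]dimethylsilane (dimethyl acetal of 6) | COc1cc(C(OC)OC)cc(OC)c1O[Si](C)(C)C(C)(C)C
F5 | step 8 | (2R)-2-[4-(tert-butyldimethylsilyloxy)-3,5-dimethoxyphenyl]-4-{[4-(tert-butyldimethylsilyloxy)-3,5-dimethoxyphenyl](triethylsilyloxy)methylidene}oxolane-3-carbaldehyde (mirror image of 12) | COc1cc(C(O[Si](CC)(CC)CC)=C2CO[C@@H](c3cc(OC)c(O[Si](C)(C)C(C)(C)C)c(OC)c3)C2C=O)cc(OC)c1O[Si](C)(C)C(C)(C)C
F6 | step 8 | (2R)-4-[4-(tert-butyldimethylsilyloxy)-3,5-dimethoxybenzoyl]-2-[4-(tert-butyldimethylsilyloxy)-3,5-dimethoxyphenyl]oxolane-3-carbaldehyde, C3/C4 epimer mixture (mirror image of 13) | COc1cc(C(=O)C2CO[C@@H](c3cc(OC)c(O[Si](C)(C)C(C)(C)C)c(OC)c3)C2C=O)cc(OC)c1O[Si](C)(C)C(C)(C)C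
F7 | step 8 | (2R,3R,4R)-4-[4-(tert-butyldimethylsilyloxy)-3,5-dimethoxybenzoyl]-2-[4-(tert-butyldimethylsilyloxy)-3,5-dimethoxyphenyl]oxolane-3-carbaldehyde (enantiomer of 14) | COc1cc(C(=O)[C@H]2CO[C@@H](c3cc(OC)c(O[Si](C)(C)C(C)(C)C)c(OC)c3)[C@@H]2C=O)cc(OC)c1O[Si](C)(C)C(C)(C)C
F8 | step 8 | (4R,5R)-1,3-dimethyl-4,5-diphenylimidazolidin-2-yl aminal of 14 (imidazolidine C2 attached to oxolane C3 of the 2S,3,4S all-trans series) | COc1cc(C(=O)[C@@H]2CO[C@H](c3cc(OC)c(O[Si](C)(C)C(C)(C)C)c(OC)c3)[C@H]2C4N(C)[C@H](c5ccccc5)[C@@H](c5ccccc5)N4C)cc(OC)c1O[Si](C)(C)C(C)(C)C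
F9 | step 8 | (4R,5R)-1,3-dimethyl-4,5-diphenylimidazolidin-2-yl aminal of F7 (diastereomer of F8) | COc1cc(C(=O)[C@H]2CO[C@@H](c3cc(OC)c(O[Si](C)(C)C(C)(C)C)c(OC)c3)[C@@H]2C4N(C)[C@H](c5ccccc5)[C@@H](c5ccccc5)N4C)cc(OC)c1O[Si](C)(C)C(C)(C)C
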